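**Plan**
- Cuts: the three O–Si bonds go last. Ring B is taken back from the resorcinol to the cyclohexane-1,3-dione level and opened at C1'–C6' and C4'–C5'. The resulting enone is cut at its C=C bond (olefination) and the benzofuran at its C2–CHO bond.
- Enabling feature: in ring B the oxygens at C3' and C5' are 1,3-related, and the prenyl groups at C2' and C6' flank the benzofuranyl carbon C1'. In the saturated dione these carbons are positions 4, 5 and 6, and each annulation partner delivers its carbon already substituted. Direct prenylation of a dione or resorcinol would hit C4' instead.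
- Forward: the benzofuran bicycle is bought intact, silylated at O6 and formylated at C2. Olefination with a prenylated ketophosphonate gives the α-prenyl enone. Ring B, the only ring made, closes in a one-flask Mukaiyama–Michael/Claisen annulation with the ketene silyl acetal of ethyl 5-methylhex-4-enoate.
- Endgame: double O-silylation to a cyclohexadiene, DDQ dehydrogenation and a single fluoride treatment, so no acid meets the ortho-prenyl phenols.
- Stereochemistry: the target has no stereocentre and no E/Z alkene. The three centres made in the annulation are transient (all-trans meso dione expected under equilibration) and are erased on aromatisation.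

Key step: step 6

Assumption: benzofuran-6-ol and ethyl 5-methylhex-4-enoate are taken as catalogue chemicals, and every 1,3-dione is drawn as its diketo tautomer although the enol form should dominate in solution.

**Step 1**
Reactants: 1 benzofuran-6-ol
Product: 2 6-(triisopropylsilyloxy)benzofuran
Conditions: iPr3SiCl (1.1 equiv), imidazole (2 equiv), DMF, rt
Reagents that add atoms: triisopropylsilyl chloride, CC(C)[Si](Cl)(C(C)C)C(C)C
Why: Imidazole-promoted O-silylation of a phenol is routine, and the bulky silyl ether should withstand n-BuLi, NaH and KOtBu, discourage lithiation next to the oxygen and leave with fluoride at the end.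

**Step 2**
Reactants: 2 6-(triisopropylsilyloxy)benzofuran
Product: 4 6-(triisopropylsilyloxy)benzofuran-2-carbaldehyde, via 2-lithiobenzofuran 3 (not isolated)
Conditions: n-BuLi (1.1 equiv), THF, −78 °C; DMF (2 equiv), −78 → 0 °C; H2O
Reagents that add atoms: N,N-dimethylformamide, CN(C)C=O
Why: C2–H is the most acidic position of a benzofuran, so heteroaryl α-lithiation followed by DMF formylation of the aryllithium should place the aldehyde at C2 only.

**Step 3**
Reactants: 5 dimethyl (2-oxopropyl)phosphonate; 6 prenyl bromide (1-bromo-3-methylbut-2-ene)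
Product: 8 dimethyl (6-methyl-2-oxohept-5-en-3-yl)phosphonate (racemic), via sodium phosphonoenolate 7 (not isolated)
Conditions: NaH (1.0 equiv), THF, 0 °C; 6 (0.9 equiv), 0 °C → rt
Reagents that add atoms: none
Why: SN2 C-alkylation of the doubly stabilised β-ketophosphonate anion with a reactive allylic bromide is standard, keeping 6 limiting suppresses a second alkylation, and the new racemic centre disappears in step 4.

**Step 4**
Reactants: 8 dimethyl (6-methyl-2-oxohept-5-en-3-yl)phosphonate; 4 6-(triisopropylsilyloxy)benzofuran-2-carbaldehyde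
Product: 10 (3E)-6-methyl-3-{[6-(triisopropylsilyloxy)benzofuran-2-yl]methylidene}hept-5-en-2-one, via sodium phosphonate carbanion 9 (not isolated)
Conditions: 8 (1.3 equiv), NaH (1.2 equiv), THF, 0 °C; 4, 0 → 50 °C
Reagents that add atoms: none
Why: Horner–Wadsworth–Emmons olefination of a non-enolisable heteroaryl aldehyde with an α-alkyl β-ketophosphonate should give the trisubstituted enone mainly as the E isomer (aryl trans to acetyl) because the addition is reversible, and either geometry would serve in step 6.

**Step 5**
Reactants: 11 ethyl 5-methylhex-4-enoate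
Product: 13 (1E)-1-ethoxy-5-methyl-1-(trimethylsilyloxy)hexa-1,4-diene, via lithium enolate 12 (not isolated)
Conditions: LiN(iPr)2 (1.1 equiv), THF, −78 °C; Me3SiCl (1.3 equiv), −78 °C → rt; pentane, filtration, distillation
Reagents that add atoms: chlorotrimethylsilane, C[Si](C)(C)Cl
Why: Kinetic ester deprotonation and O-silylation of the lithium enolate is the standard ketene silyl acetal synthesis, the cyclic transition state in neat THF favours the E acetal, and the geometry does not matter because the derived stereocentre is later erased.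

**Step 6**
Reactants: 10 (3E)-6-methyl-3-{[6-(triisopropylsilyloxy)benzofuran-2-yl]methylidene}hept-5-en-2-one; 13 (1E)-1-ethoxy-5-methyl-1-(trimethylsilyloxy)hexa-1,4-diene
Product: 16 meso-4,6-bis(3-methylbut-2-enyl)-5-[6-(triisopropylsilyloxy)benzofuran-2-yl]cyclohexane-1,3-dione (aryl trans to both prenyl groups), via silyl enol ether adduct 14 (not isolated), via potassium dionate 15 (not isolated)
Conditions: 13 (1.3 equiv), Me3SiOTf (10 mol %), CH2Cl2, −78 → −40 °C; Et3N (20 mol %), evaporate; KOtBu (2.2 equiv), THF–t-BuOH 10:1, 0 °C → rt; 1 M HCl to pH 4, 0 °C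
Reagents that add atoms: none
Why: Me3SiOTf silylates the enone oxygen of 10 and the single nucleophilic carbon of 13 attacks the benzofuranyl-bearing β-carbon (C1'–C6' bond) with silyl transfer to give 14, and this non-basic Mukaiyama–Michael manifold avoids the carbonyl attack and acetyl deprotonation that a lithium ester enolate would risk. KOtBu then strips the silyl group from 14, the freed enolate equilibrates through t-BuOH to the methyl side, and that carbon attacks the ester carbonyl with loss of ethoxide (C4'–C5' bond), closing ring B in a 6-(enolendo)-exo-trig Claisen condensation. The closest known chemistry is the Michael–Claisen annulation of enones with ester donors to cyclohexane-1,3-diones, together with the base-induced cyclisation of 5-oxohexanoates. The substrate secures the regiochemistry, because closure from the internal enolate carbon would need a four-membered ring, a simple ester enolate is too poor a leaving group for retro-Michael cleavage, and deprotonation to the dionate 15 makes the closure irreversible. The three new centres (C1', C2', C6') are under thermodynamic control, since both prenyl-bearing carbons sit next to carbonyl groups and can epimerise, so the all-equatorial meso isomer with the aryl group trans to both prenyl groups is expected. Any other diastereomer is equally usable because all three centres vanish by step 8.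

**Step 7**
Reactants: 16 meso-4,6-bis(3-methylbut-2-enyl)-5-[6-(triisopropylsilyloxy)benzofuran-2-yl]cyclohexane-1,3-dione
Product: 17 rac-trans-2-[3,5-bis(tert-butyldimethylsilyloxy)-2,6-bis(3-methylbut-2-enyl)cyclohexa-2,4-dien-1-yl]-6-(triisopropylsilyloxy)benzofuran (aryl at C1 trans to prenyl at C6 of the diene ring)
Conditions: tBuMe2SiOTf (2.5 equiv), Et3N (4 equiv), CH2Cl2, 0 °C → rt; pentane, cold aq NaHCO3 wash, used crude
Reagents that add atoms: tert-butyldimethylsilyl triflate, CC(C)(C)[Si](C)(C)OS(=O)(=O)C(F)(F)F
Why: In this soft enolisation with a silyl triflate and an amine the enol oxygen is silylated first, a second silylation at the vinylogous ester carbonyl gives a symmetrical 1,3-bis(silyloxy)allyl cation, and loss of the axial proton from either prenyl-bearing carbon leads to the same racemic cross-conjugated diene, whose two remaining centres keep their trans relation.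

**Step 8**
Reactants: 17 rac-trans-2-[3,5-bis(tert-butyldimethylsilyloxy)-2,6-bis(3-methylbut-2-enyl)cyclohexa-2,4-dien-1-yl]-6-(triisopropylsilyloxy)benzofuran
Product: 18 2-[3,5-bis(tert-butyldimethylsilyloxy)-2,6-bis(3-methylbut-2-enyl)phenyl]-6-(triisopropylsilyloxy)benzofuran
Conditions: DDQ (1.05 equiv), PhMe, 0 °C → rt
Reagents that add atoms: none
Why: In this DDQ dehydrogenation of a cyclohexa-1,3-diene, hydride loss from the benzofuranyl-bearing carbon gives a cyclohexadienyl cation stabilised by both silyloxy groups, proton loss from the neighbouring carbon gives the arene, and because both phenols emerge silylated the oxidative chromene formation known for free ortho-prenyl phenols cannot start.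

**Step 9**
Reactants: 18 2-[3,5-bis(tert-butyldimethylsilyloxy)-2,6-bis(3-methylbut-2-enyl)phenyl]-6-(triisopropylsilyloxy)benzofuran
Product: 19 mulberrofuran V [5-(6-hydroxybenzofuran-2-yl)-4,6-bis(3-methylbut-2-enyl)benzene-1,3-diol]
Conditions: Bu4NF (3.5 equiv), AcOH (3.5 equiv), THF, 0 °C → rt
Reagents that add atoms: none
Why: Fluoride-induced cleavage of aryl silyl ethers, buffered with AcOH, should free all three phenols at once under conditions too mild for prenyl–phenol cyclisation to chromans.

**Compound list**
1 | benzofuran-6-ol | Oc1ccc2ccoc2c1 | starting material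
2 | 6-(triisopropylsilyloxy)benzofuran | CC(C)[Si](Oc1ccc2ccoc2c1)(C(C)C)C(C)C | intermediate
3 | 2-lithio-6-(triisopropylsilyloxy)benzofuran | [Li]c1cc2ccc(O[Si](C(C)C)(C(C)C)C(C)C)cc2o1 | intermediate (not isolated)
4 | 6-(triisopropylsilyloxy)benzofuran-2-carbaldehyde | O=Cc1cc2ccc(O[Si](C(C)C)(C(C)C)C(C)C)cc2o1 | intermediate
5 | dimethyl (2-oxopropyl)phosphonate | COP(=O)(OC)CC(C)=O | starting material
6 | prenyl bromide (1-bromo-3-methylbut-2-ene) | CC(C)=CCBr | starting material
7 | sodium salt of 5 (anion at the carbon between P and C=O) | [Na+].COP(=O)(OC)[CH-]C(C)=O | intermediate (not isolated)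
8 | dimethyl (6-methyl-2-oxohept-5-en-3-yl)phosphonate, racemic | COP(=O)(OC)C(CC=C(C)C)C(C)=O | intermediate
9 | sodium salt of 8 (anion at the phosphorus-bearing carbon) | [Na+].COP(=O)(OC)[C-](CC=C(C)C)C(C)=O | intermediate (not isolated)
10 | (3E)-6-methyl-3-{[6-(triisopropylsilyloxy)benzofuran-2-yl]methylidene}hept-5-en-2-one | CC(=O)/C(CC=C(C)C)=C/c1cc2ccc(O[Si](C(C)C)(C(C)C)C(C)C)cc2o1 | intermediate
11 | ethyl 5-methylhex-4-enoate | CCOC(=O)CCC=C(C)C | starting material
12 | lithium enolate of 11 (alkyl chain trans to OLi) | [Li+].CCO/C([O-])=C\CC=C(C)C | intermediate (not isolated)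
13 | (1E)-1-ethoxy-5-methyl-1-(trimethylsilyloxy)hexa-1,4-diene | CCO/C(O[Si](C)(C)C)=C\CC=C(C)C | intermediate
14 | ethyl 7-methyl-2-(3-methylbut-2-enyl)-3-[6-(triisopropylsilyloxy)benzofuran-2-yl]-4-[1-(trimethylsilyloxy)ethylidene]oct-6-enoate, diastereomer mixture | CCOC(=O)C(CC=C(C)C)C(c1cc2ccc(O[Si](C(C)C)(C(C)C)C(C)C)cc2o1)C(CC=C(C)C)=C(C)O[Si](C)(C)C | intermediate (not isolated)
15 | potassium enolate of 16 (delocalised 1,3-dionate) | [K+].[O-]C1=CC(=O)[C@@H](CC=C(C)C)[C@H](c2cc3ccc(O[Si](C(C)C)(C(C)C)C(C)C)cc3o2)[C@H]1CC=C(C)C | intermediate (not isolated)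
16 | meso-4,6-bis(3-methylbut-2-enyl)-5-[6-(triisopropylsilyloxy)benzofuran-2-yl]cyclohexane-1,3-dione, aryl trans to both prenyl groups | O=C1CC(=O)[C@@H](CC=C(C)C)[C@H](c2cc3ccc(O[Si](C(C)C)(C(C)C)C(C)C)cc3o2)[C@H]1CC=C(C)C | intermediate
17 | rac-trans-2-[3,5-bis(tert-butyldimethylsilyloxy)-2,6-bis(3-methylbut-2-enyl)cyclohexa-2,4-dien-1-yl]-6-(triisopropylsilyloxy)benzofuran, one enantiomer drawn | CC(C)(C)[Si](C)(C)OC1=CC(O[Si](C)(C)C(C)(C)C)=C(CC=C(C)C)[C@H](c2cc3ccc(O[Si](C(C)C)(C(C)C)C(C)C)cc3o2)[C@H]1CC=C(C)C | intermediate
18 | 2-[3,5-bis(tert-butyldimethylsilyloxy)-2,6-bis(3-methylbut-2-enyl)phenyl]-6-(triisopropylsilyloxy)benzofuran | CC(C)=CCc1c(O[Si](C)(C)C(C)(C)C)cc(O[Si](C)(C)C(C)(C)C)c(CC=C(C)C)c1-c1cc2ccc(O[Si](C(C)C)(C(C)C)C(C)C)cc2o1 | intermediate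
19 | mulberrofuran V | CC(C)=CCc1c(O)cc(O)c(CC=C(C)C)c1-c1cc2ccc(O)cc2o1 | target

**Step count**
- Total: 9 steps.
- Longest linear sequence: 7 steps (steps 1, 2, 4, 6, 7, 8, 9).

**Steps most likely to fail**

Risk 1, step 6.
- The first bond must form between an α-branched acceptor, whose β-carbon carries an electron-rich heteroaryl group, and a branched nucleophile.
- The conjugate addition may therefore be slow, may divert to attack at the carbonyl group, or may be outrun by decay of the ketene acetal.
- The fallback adds the second prenyl group after ring closure instead of bringing it in with the donor.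
- It sets out from 10. The unbranched, commercial 1-(tert-butyldimethylsilyloxy)-1-methoxyethene is added under the same silyl triflate catalysis to give methyl 4-[1-(tert-butyldimethylsilyloxy)ethylidene]-7-methyl-3-[6-(triisopropylsilyloxy)benzofuran-2-yl]oct-6-enoate F1.
- Cold dilute HCl in THF hydrolyses the enol ether to methyl 4-acetyl-7-methyl-3-[6-(triisopropylsilyloxy)benzofuran-2-yl]oct-6-enoate F2.
- KOtBu in THF closes this to trans-4-(3-methylbut-2-enyl)-5-[6-(triisopropylsilyloxy)benzofuran-2-yl]cyclohexane-1,3-dione F3.
- The dianion of that dione (LiN(iPr)2, 2.2 equiv, THF–DMPU) is alkylated by 6 at the less hindered ring methylene, anti to the aryl group. This γ-alkylation comes back to the route at 16.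

Risk 2, step 8.
- DDQ may abstract hydride from the doubly allylic prenyl CH2 on the diene instead of from the ring.
- It may form quinone adducts with the dienol ether, or go on to oxidise the electron-rich product.
- The fallback replaces hydride abstraction by a selenoxide syn elimination and sets out from 17.
- PhSeCl in CH2Cl2 at −78 °C should selenenylate the prenyl-bearing terminus of the dienol ether from the face opposite the aryl group. This gives 3-(tert-butyldimethylsilyloxy)-4,6-bis(3-methylbut-2-enyl)-6-(phenylselanyl)-5-[6-(triisopropylsilyloxy)benzofuran-2-yl]cyclohex-2-en-1-one F4.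
- mCPBA (1 equiv, −78 °C) oxidises selenium in preference to the alkenes to give the corresponding selenoxide F5.
- Warming in the presence of iPr2NH brings about elimination towards the cis ring hydrogen and enolisation to 5-(tert-butyldimethylsilyloxy)-2,4-bis(3-methylbut-2-enyl)-3-[6-(triisopropylsilyloxy)benzofuran-2-yl]phenol F6.
- Bu4NF/AcOH as in step 9 then comes back to the route at 19.

Risk 3, step 4.
- The fully substituted phosphonate carbanion may add to the aldehyde or collapse only sluggishly.
- Prolonged heating could then erode the aldehyde or the silyl ether.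
- The fallback builds the prenyl group by allylic substitution instead of carrying it on phosphorus, and sets out from 4.
- A Morita–Baylis–Hillman reaction with methyl vinyl ketone (DABCO) gives 3-{hydroxy[6-(triisopropylsilyloxy)benzofuran-2-yl]methyl}but-3-en-2-one F7.
- Ac2O, pyridine and DMAP convert it into 2-methylidene-3-oxo-1-[6-(triisopropylsilyloxy)benzofuran-2-yl]butyl acetate F8.
- SN2' displacement of the acetate with 2-methylprop-1-enylmagnesium bromide and CuI (10 mol %) in THF at −78 °C creates the prenyl chain and the E-trisubstituted alkene together. This comes back to the route at 10.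

**Further compounds**
F1 | step 6 | methyl 4-[1-(tert-butyldimethylsilyloxy)ethylidene]-7-methyl-3-[6-(triisopropylsilyloxy)benzofuran-2-yl]oct-6-enoate (racemic, alkene geometry not defined) | COC(=O)CC(c1cc2ccc(O[Si](C(C)C)(C(C)C)C(C)C)cc2o1)C(CC=C(C)C)=C(C)O[Si](C)(C)C(C)(C)C
F2 | step 6 | methyl 4-acetyl-7-methyl-3-[6-(triisopropylsilyloxy)benzofuran-2-yl]oct-6-enoate (diastereomer mixture) | COC(=O)CC(c1cc2ccc(O[Si](C(C)C)(C(C)C)C(C)C)cc2o1)C(CC=C(C)C)C(C)=O
F3 | step 6 | rac-trans-4-(3-methylbut-2-enyl)-5-[6-(triisopropylsilyloxy)benzofuran-2-yl]cyclohexane-1,3-dione | O=C1CC(=O)[C@@H](CC=C(C)C)[C@H](c2cc3ccc(O[Si](C(C)C)(C(C)C)C(C)C)cc3o2)C1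
F4 | step 8 | 3-(tert-butyldimethylsilyloxy)-4,6-bis(3-methylbut-2-enyl)-6-(phenylselanyl)-5-[6-(triisopropylsilyloxy)benzofuran-2-yl]cyclohex-2-en-1-one (racemic, selenium and C4 prenyl both trans to aryl) | O=C1C=C(O[Si](C)(C)C(C)(C)C)[C@@H](CC=C(C)C)[C@H](c2cc3ccc(O[Si](C(C)C)(C(C)C)C(C)C)cc3o2)[C@@]1(CC=C(C)C)[Se]c1ccccc1
F5 | step 8 | selenoxide of F4 (configuration at selenium not defined) | O=C1C=C(O[Si](C)(C)C(C)(C)C)[C@@H](CC=C(C)C)[C@H](c2cc3ccc(O[Si](C(C)C)(C(C)C)C(C)C)cc3o2)[C@@]1(CC=C(C)C)[Se](=O)c1ccccc1
F6 | step 8 | 5-(tert-butyldimethylsilyloxy)-2,4-bis(3-methylbut-2-enyl)-3-[6-(triisopropylsilyloxy)benzofuran-2-yl]phenol | CC(C)=CCc1c(O)cc(O[Si](C)(C)C(C)(C)C)c(CC=C(C)C)c1-c1cc2ccc(O[Si](C(C)C)(C(C)C)C(C)C)cc2o1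
F7 | step 4 | 3-{hydroxy[6-(triisopropylsilyloxy)benzofuran-2-yl]methyl}but-3-en-2-one (racemic) | CC(=O)C(=C)C(O)c1cc2ccc(O[Si](C(C)C)(C(C)C)C(C)C)cc2o1
F8 | step 4 | 2-methylidene-3-oxo-1-[6-(triisopropylsilyloxy)benzofuran-2-yl]butyl acetate (racemic) | CC(=O)OC(C(=C)C(C)=O)c1cc2ccc(O[Si](C(C)C)(C(C)C)C(C)C)cc2o1
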